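## Structural features

The target is a 7,8-dihydro-6H-isochromen-6-one. A pyran ring (O2, C1, C8a, C4a, C4, C3) is fused through C4a–C8a to a carbocycle (C4a, C5, C6, C7, C8, C8a). The C3=C4, C1=C8a and C4a=C5 double bonds and the C6 ketone form one push–pull chromophore that runs from O2 to the C6 carbonyl. C3 carries an (E)-3-acetoxyprop-1-enyl chain (C1'–C3'). C7 is the only stereocentre, a quaternary S carbon with a methyl group and an oxygen esterified by orsellinic acid; it lies between the C6 ketone and the C8 methylene, so no other stereocentre is adjacent. The fragile groups are: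

- the primary allylic acetate, which ends a trienyl system donor-substituted by O2 and is easily ionised by acids, Lewis acids or zerovalent palladium and cleaved by nucleophilic base;
- C1, which is electrophilic (a doubly vinylogous formate carbon);
- the tertiary α-ketol ester;
- the two free phenols.

The real difficulties are the oxygenated quaternary C7 in one absolute sense, a pyran synthesis that keeps the side chain away from the ring-forming chemistry, and the esterification of a tertiary alcohol with a di-ortho-substituted benzoic acid. The key step uses the fact that O2–C3 can be raised to the lactone level. With a carbonyl at C3, C4 is the α-carbon of an acetic acid unit, so the pyran comes from an acetate residue joined to C4a (C4–C4a) whose carboxyl oxygen closes onto the electrophilic C1 (O2–C1). The same C3 carbonyl later serves, as its enol triflate, as the attachment point for C1'–C3'.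

## Logic of the disconnections

**24 ⇒ 23.** No skeletal bond is cut; two aryl O–H bonds become O–Si. The phenols must be silent while the C7 ester is made, and silicon leaves with buffered fluoride, which spares the allylic acetate, the hindered ester and C1. The forward step must be a clean, near-neutral desilylation.

**23 ⇒ 19 + 22.** The acyl C–O bond of the C7 ester is cut, which removes the whole aromatic unit and leaves a core alcohol carrying every other feature. The ester is placed after the lactone stage because in 15 the C4 methylene is more acidic than the tertiary hydroxyl is nucleophilic and would take the acyl group first. The forward step must join a tertiary alcohol and a di-ortho-substituted acyl donor without nucleophilic or basic reagents.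

**22 ⇒ 21 ⇒ 20.** Only C–Cl and O–Si bonds are changed. The silyl ester in 21 allows direct, neutral conversion into 22, so the aryl silyl ethers never meet hydrogen chloride.

**19 ⇒ 16 + 18.** The C3–C1' bond is cut between two sp2 carbons. The acetate-bearing chain then enters as one unit after the ring chemistry is over. The forward coupling must be faster than ionisation of the allylic acetate and must keep the E geometry.

**18 ⇒ 17.** The C1'–B bond is cut; syn addition of H–B to the alkyne sets the E alkene in one step.

**16 ⇒ 15.** The C3–O–S bond is cut, which reveals the lactone. Enolisation of 15 towards C4 creates the C3=C4 bond and completes the chromophore while the oxygen becomes a leaving group. The forward step must sulfonylate the enol oxygen and leave the free C7 hydroxyl alone.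

**15 ⇒ 10 + 12 (through 13 and 14).** O2–C1 and C4–C4a are cut. The bicycle falls to a monocyclic triflate and a two-carbon zinc enolate, and the pyran oxygen is traced to a carboxyl group. The forward step must couple at C4a, not at C1 or C6, and the acid must then displace methanol at C1.

**12 ⇒ 11.** The C–Zn bond is cut; zinc inserts into the C–Br bond.

**10 ⇒ 9 ⇒ 7.** The C4a–O–S bond and then the C7–O–Si bond are cut. 7 holds all carbons of the carbocycle plus C1. The forward steps must distinguish the two diketone oxygens (C4a against C6) and silylate only the tertiary hydroxyl in the end.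

**7 ⇒ 3 + 5 (through 6).** C7–C8 and C5–C6 are cut, each next to a carbonyl group, so they map onto a conjugate addition and a Claisen-type acylation. The stereocentre is carried by 3 and the C1 carbon by 5. The enolate of 3 must react on the face away from its tert-butyl group, and the ring carbonyl of 3 must serve as the acyl donor.

**3 ⇒ 1 + 2 and 5 ⇒ 4.** The acetal C–O bonds of 3 and the C8a=C8 bond of 5 are cut, leading to a chiral-pool acid, an aldehyde and a keto acetal that take up one carbon from formaldehyde.

## Other disconnections considered

**Alternative 1:** The cut is C7–C8 and C5–C6 of the carbocycle. In the forward step a lactate-derived dioxolanone enolate adds to an acetal-bearing enone, and the acetyl enolate then closes onto the dioxolanone carbonyl with loss of pivalaldehyde. The product is (S,E)-4-hydroxy-6-(methoxymethylene)-4-methylcyclohexane-1,3-dione A1, the same compound as 7.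
- In favour: one operation builds the carbocycle, sets C7 from the chiral pool and delivers C4a, C6 and C1 at the right oxidation levels.
- Against: as a centrepiece it leaves the pyran, the side chain and the ester unsolved; A1 has two diketone oxygens that still need to be told apart; the rarer enantiomer of lactic acid is required.
- Comparison: the chosen key step builds the pyran from exactly this kind of intermediate, so the two are complementary, and the route uses this transformation as step 3. The alternative is the better of the two on stereochemistry, since it creates the stereocentre and step 7 creates none. It is equal in bonds and rings formed (two bonds, one ring each). Step economy is identical, because any plan through A1 needs a pyran synthesis afterwards.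

**Alternative 2:** The cut is C6–C7. The precursor would be (E)-3-[4-(2-oxoethylidene)-5-(2-oxopropyl)-4H-pyran-2-yl]prop-2-en-1-yl acetate A2. A chiral triazolium-derived carbene would convert its C6 aldehyde into an acyl anion equivalent that adds to the C7 methyl ketone, closing the carbocycle and creating C7. The product is (S)-3-[(E)-3-acetoxyprop-1-enyl]-7-hydroxy-7-methyl-7,8-dihydro-6H-isochromen-6-one A3, the same compound as 19.
- In favour: the stereocentre is made catalytically, no auxiliary and no C7 protecting group are needed, and aldehyde–ketone benzoin closures to six-membered tertiary α-ketols are an established reaction type.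
- Against: the aldehyde of A2 is conjugated to O2 along two paths and is a poor partner for the carbene. The C8 methylene between ketone and pyran is acidic and could enter aldol chemistry under the base that frees the carbene. The exocyclic C4a=C5 geometry must point the aldehyde towards the ketone arm. The carbene could also attack C1 or the allylic acetate. A2 itself has no obvious short synthesis.
- Comparison: the alternative is better in principle on stereochemical economy (catalyst control against a stoichiometric chiral-pool acetal). From A3 onwards the two plans are equal, with the same two steps to the target. On mechanism the chosen plan is safer, because it uses the natural electrophilicity of C1, whereas the alternative asks a carbonyl deactivated by that same polarity to react first. Overall step count would favour the alternative only if A2 were accessible in about six steps.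

**Alternative 3:** The cut is C3–C4 and O2–C1. The enone (S,E)-4-(methoxymethylene)-3,6-dimethyl-6-(triethylsilyloxy)cyclohex-2-en-1-one A4 would be converted into its silyl dienol ether by deprotonation at the C4 methyl group and acylated there by (E)-4-acetoxybut-2-enoyl chloride A5 with ZnCl2. Acid would then make the C3 enol oxygen displace methanol at C1. The product is the core as its C7 triethylsilyl ether A6.
- In favour: the pyran and the complete side chain arrive in one operation, without palladium or triflates, and the closure onto C1 uses the same polarity as the chosen plan (equal on that point). The route would be three or four steps shorter, so it is better on step economy.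
- Against: the dienolate can be acylated at C5 as well as at C4. A5 is at once an acid chloride, a conjugate acceptor and an allylic acetate, and may ionise or polymerise with ZnCl2. The acylation product is highly enolisable and may be acylated twice. The C7 silyl ether must later be removed next to the allylic acetate. The side chain is committed early and cannot be varied.
- Comparison: the chosen plan replaces one uncertain vinylogous C-acylation by two couplings whose sites are fixed by triflates, and it keeps the allylic acetate away from every Lewis-acidic or strongly acidic step. The alternative is more convergent and would be the better route if the C4 selectivity held.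

Key step: step 7

Remark on the chemistry: position numbers follow the isochromene numbering of the target (C1, O2, C3, C4, C4a, C5, C6, C7, C8, C8a; side chain C1'–C3'), also in monocyclic precursors. The methoxymethylene group is drawn E, but its geometry is of no consequence because C1 passes through an sp3 stage during ring closure.

Remark on the chemistry: C7 is S in 7, 9, 10, 13–16, 19, 23 and 24. It derives from (R)-lactic acid with retention; the descriptor changes only because the new C8 substituent outranks methyl.

Remark on the chemistry: the alkenylboronate 18 is made in one step from propargyl acetate and is not assumed to be purchasable.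

## Route

Step 1
Reactants: 1 (R)-lactic acid; 2 pivalaldehyde
Product: 3 (2R,5R)-2-tert-butyl-5-methyl-1,3-dioxolan-4-one (cis)
Conditions: TsOH·H2O (cat.), H2SO4 (cat.), pentane, reflux with azeotropic removal of water; recrystallisation from pentane/Et2O, −78 °C
Reagents that add atoms: none
Why: Acid-catalysed acetalisation of an α-hydroxy acid; the cis-2,5-disubstituted dioxolanone is the thermodynamic and crystalline isomer, so the lactate configuration is copied onto the acetal carbon (self-regeneration of stereocentres).

Step 2
Reactants: 4 4,4-dimethoxybutan-2-one
Product: 5 3-(dimethoxymethyl)but-3-en-2-one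
Conditions: (CH2O)n, i-Pr2NH2+ CF3CO2− (1 equiv), CF3CO2H (10 mol %), THF, 65 °C; used freshly distilled
Reagents that add atoms: formaldehyde (as paraformaldehyde), C=O
Why: Amine-salt-mediated α-methylenation (Mannich condensation followed by β-elimination of the amine); the more substituted and more acidic C3 methylene between ketone and acetal should react in preference to the methyl group, and the weakly acidic medium should leave the dimethyl acetal intact.

Step 3
Reactants: 3 (2R,5R)-2-tert-butyl-5-methyl-1,3-dioxolan-4-one; 5 3-(dimethoxymethyl)but-3-en-2-one
Product: 7 (S,E)-4-hydroxy-6-(methoxymethylene)-4-methylcyclohexane-1,3-dione, via Michael adduct 6 (not isolated)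
Conditions: LiN(i-Pr)2, THF, −78 °C; 5, −78 °C; then LiN(SiMe3)2, −78 → 0 °C; aq NH4Cl
Reagents that add atoms: none
Why: Michael–Dieckmann annulation: the lithium enolate of 3 adds to the unsubstituted terminus of 5 on the face away from the tert-butyl group (C7–C8), which fixes C7 as S because the new bond takes the place of the lactate hydrogen; the adduct enolate loses methoxide to give the methoxymethylene ketone, and its acetyl enolate (second base) attacks the dioxolanone carbonyl in a 6-exo-trig Claisen closure (C5–C6) that expels pivalaldehyde and ends at the stable β-diketonate.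

Step 4
Reactants: 7 (S,E)-4-hydroxy-6-(methoxymethylene)-4-methylcyclohexane-1,3-dione
Product: 9 (S,E)-6-(methoxymethylene)-4-methyl-4-(triethylsilyloxy)cyclohexane-1,3-dione, via bis-silyl ether 8 (not isolated)
Conditions: Et3SiOTf (2.5 equiv), 2,6-lutidine, CH2Cl2, −78 → 0 °C; then MeOH, 0 °C
Reagents that add atoms: triethylsilyl trifluoromethanesulfonate, CC[Si](CC)(CC)OS(=O)(=O)C(F)(F)F
Why: Silyl triflate with a hindered pyridine silylates the tertiary alcohol and also the diketone enol; the resulting vinylogous silyl ester is solvolysed by methanol within minutes, while the tertiary silyl ether should be untouched.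

Step 5
Reactants: 9 (S,E)-6-(methoxymethylene)-4-methyl-4-(triethylsilyloxy)cyclohexane-1,3-dione
Product: 10 (S,E)-6-(methoxymethylene)-4-methyl-3-oxo-4-(triethylsilyloxy)cyclohex-1-en-1-yl trifluoromethanesulfonate
Conditions: PhNTf2, i-Pr2NEt, CH2Cl2, 0 °C → rt
Reagents that add atoms: N-phenylbis(trifluoromethanesulfonimide), O=S(=O)(N(c1ccccc1)S(=O)(=O)C(F)(F)F)C(F)(F)F
Why: O-Sulfonylation of the ammonium β-diketonate (enol triflate formation); the C4a oxygen is the unhindered one, since the C6 oxygen is flanked by the quaternary C7 with its silyl ether, and the C4a triflate keeps the linear MeO–C1=C8a–C4a=C5–C6=O conjugation, so kinetic and thermodynamic factors both point to 10.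

Step 6
Reactants: 11 tert-butyl bromoacetate
Product: 12 bromozinc tert-butyl acetate (Reformatsky reagent, THF solution)
Conditions: Zn dust (activated with Me3SiCl and BrCH2CH2Br), THF, rt → 40 °C; titrated and used as a solution
Reagents that add atoms: zinc, [Zn]
Why: Insertion of activated zinc into the C–Br bond of an α-bromo ester (Reformatsky reagent formation); the tert-butyl ester suppresses self-condensation.

Step 7
Reactants: 10 (S,E)-6-(methoxymethylene)-4-methyl-3-oxo-4-(triethylsilyloxy)cyclohex-1-en-1-yl trifluoromethanesulfonate; 12 bromozinc tert-butyl acetate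
Product: 15 (S)-7-hydroxy-7-methyl-7,8-dihydro-4H-isochromene-3,6-dione, via coupled tert-butyl ester 13 (not isolated), via hydroxy acid 14 (not isolated)
Conditions: Pd(PPh3)4 (5 mol %), THF, rt → 45 °C; aq NH4Cl wash, concentrate; then CF3CO2H/CH2Cl2 (1:3), 0 °C → rt; evaporation with toluene
Reagents that add atoms: none
Why: Zerovalent palladium inserts into the C4a–O bond of the β-acyl vinyl triflate 10, the zinc enolate 12 transmetalates through carbon, and reductive elimination forms C4–C4a to give 13; the closest known reaction type is the Negishi-type coupling of Reformatsky reagents with aryl and vinyl halides or triflates. Trifluoroacetic acid then removes the tert-butyl group as isobutene and the silyl group as its trifluoroacetate to give 14, and protonation of the C6 carbonyl turns the MeO–C1=C8a–C4a=C5–C6=O unit into an extended oxocarbenium ion that is electrophilic at C1. The carboxyl oxygen adds to C1 and methanol is expelled, which forms O2–C1 and closes the six-membered enol lactone; this closure is 6-endo-trig with respect to the C8a=C1 bond, or equivalently 6-exo-trig onto the C1=O+Me form, and either count is a favoured mode because C4, C4a, C8a and C1 are held cis on the ring. The known analogy for this second stage is the acid-mediated lactonisation of carboxylic acids onto alkoxymethylene ketones by addition–elimination. No stereocentre is created, and C7 is not enolisable and is not touched. The selectivity needed is coupling at C4a in preference to attack of the zinc enolate at C1 or at the C6 carbonyl: the covalent zinc enolate is a weak nucleophile without palladium, oxidative addition into the electron-poor triflate is fast near room temperature, and the C6 ketone is deactivated by the methoxy donor and shielded by the quaternary C7 with its silyl ether. Only the acid tethered at C4a can reach C1 through a six-membered transition state, so the lactonisation has no regiochemical alternative.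

Step 8
Reactants: 15 (S)-7-hydroxy-7-methyl-7,8-dihydro-4H-isochromene-3,6-dione
Product: 16 (S)-7-hydroxy-7-methyl-6-oxo-7,8-dihydro-6H-isochromen-3-yl trifluoromethanesulfonate
Conditions: PhNTf2, i-Pr2NEt, CH2Cl2, −20 → 0 °C; rapid filtration through silica, used at once
Reagents that add atoms: N-phenylbis(trifluoromethanesulfonimide), O=S(=O)(N(c1ccccc1)S(=O)(=O)C(F)(F)F)C(F)(F)F
Why: The C4 methylene of 15 is flanked by the lactone carbonyl and the dienone, so a tertiary amine suffices to form the extended enolate, which is sulfonylated on the C3 oxygen (enol triflate formation from an acidic lactone); the hindered tertiary alcohol does not react with this mild triflating agent.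

Step 9
Reactants: 17 prop-2-yn-1-yl acetate (propargyl acetate)
Product: 18 (E)-3-(4,4,5,5-tetramethyl-1,3,2-dioxaborolan-2-yl)prop-2-en-1-yl acetate
Conditions: pinacolborane (1.1 equiv), Cp2Zr(H)Cl (5 mol %), Et3N (10 mol %), neat, 60 °C
Reagents that add atoms: pinacolborane, CC1(C)OBOC1(C)C
Why: Zirconium-catalysed syn hydroboration of a terminal alkyne places boron on the terminal carbon and gives the (E)-alkenylboronate; the acetate is tolerated.

Step 10
Reactants: 16 (S)-7-hydroxy-7-methyl-6-oxo-7,8-dihydro-6H-isochromen-3-yl trifluoromethanesulfonate; 18 (E)-3-(4,4,5,5-tetramethyl-1,3,2-dioxaborolan-2-yl)prop-2-en-1-yl acetate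
Product: 19 (S)-3-[(E)-3-acetoxyprop-1-enyl]-7-hydroxy-7-methyl-7,8-dihydro-6H-isochromen-6-one
Conditions: PdCl2(dppf)·CH2Cl2 (5 mol %), K3PO4 (2 M aq, 3 equiv), degassed THF, rt
Reagents that add atoms: none
Why: Suzuki–Miyaura coupling of a lactone-derived ketene acetal triflate with an alkenylboronate forms C3–C1' with retention of the E geometry; oxidative addition into the strongly activated C3–O bond at room temperature should outrun ionisation of the primary allylic acetate, and the free tertiary alcohol is a spectator.

Step 11
Reactants: 20 orsellinic acid (2,4-dihydroxy-6-methylbenzoic acid)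
Product: 21 tert-butyldimethylsilyl 2,4-bis(tert-butyldimethylsilyloxy)-6-methylbenzoate
Conditions: t-BuMe2SiCl (3.5 equiv), imidazole, DMF, rt
Reagents that add atoms: tert-butyldimethylsilyl chloride, CC(C)(C)[Si](C)(C)Cl
Why: Exhaustive silylation of both phenols and the carboxylic acid with a silyl chloride and imidazole; the silyl ester is kept because it is the direct precursor of the acid chloride.

Step 12
Reactants: 21 tert-butyldimethylsilyl 2,4-bis(tert-butyldimethylsilyloxy)-6-methylbenzoate
Product: 22 2,4-bis(tert-butyldimethylsilyloxy)-6-methylbenzoyl chloride
Conditions: (COCl)2, DMF (cat.), CH2Cl2, 0 °C → rt; evaporation, used crude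
Reagents that add atoms: oxalyl chloride, O=C(Cl)C(Cl)=O
Why: Silyl esters are converted directly into acid chlorides by the chloroiminium salt formed from (COCl)2 and DMF, with loss of the silyl chloride under neutral conditions, so the aryl silyl ethers never meet hydrogen chloride.

Step 13
Reactants: 19 (S)-3-[(E)-3-acetoxyprop-1-enyl]-7-hydroxy-7-methyl-7,8-dihydro-6H-isochromen-6-one; 22 2,4-bis(tert-butyldimethylsilyloxy)-6-methylbenzoyl chloride
Product: 23 (S)-3-[(E)-3-acetoxyprop-1-enyl]-7-methyl-6-oxo-7,8-dihydro-6H-isochromen-7-yl 2,4-bis(tert-butyldimethylsilyloxy)-6-methylbenzoate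
Conditions: AgOTf (AgOSO2CF3), 2,6-di-tert-butyl-4-methylpyridine, CH2Cl2, −40 → 0 °C, dark
Reagents that add atoms: none
Why: AgOTf abstracts chloride from the electron-rich, di-ortho-substituted aroyl chloride to give an aroyl triflate with acylium character, a linear and sterically undemanding electrophile of the kind that acylates hindered tertiary alcohols (silver-promoted esterification); the hindered pyridine only scavenges acid, so neither C1 nor the allylic acetate meets a nucleophile, and C7 keeps its configuration because the C7–O bond is not broken.

Step 14
Reactants: 23 (S)-3-[(E)-3-acetoxyprop-1-enyl]-7-methyl-6-oxo-7,8-dihydro-6H-isochromen-7-yl 2,4-bis(tert-butyldimethylsilyloxy)-6-methylbenzoate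
Product: 24 (S)-3-[(E)-3-acetoxyprop-1-enyl]-7-methyl-6-oxo-7,8-dihydro-6H-isochromen-7-yl 2,4-dihydroxy-6-methylbenzoate (CNP0115558.1)
Conditions: HF·pyridine, pyridine, THF, 0 °C
Reagents that add atoms: none
Why: Buffered fluoride cleaves the two aryl silyl ethers through Si–F bond formation; the allylic acetate, the hindered C7 ester and the chromophore should be stable to HF·pyridine in excess pyridine at 0 °C.

## Compound list

1 | (R)-lactic acid | C[C@@H](O)C(O)=O | starting material
2 | pivalaldehyde | CC(C)(C)C=O | starting material
3 | (2R,5R)-2-tert-butyl-5-methyl-1,3-dioxolan-4-one | C[C@H]1O[C@@H](C(C)(C)C)OC1=O | intermediate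
4 | 4,4-dimethoxybutan-2-one | CC(=O)CC(OC)OC | starting material
5 | 3-(dimethoxymethyl)but-3-en-2-one | CC(=O)C(=C)C(OC)OC | intermediate
6 | Michael adduct, not isolated: (2R,5S)-2-tert-butyl-5-[2-(dimethoxymethyl)-3-oxobutyl]-5-methyl-1,3-dioxolan-4-one (lithium enolate in the flask, side-chain CH undefined) | C[C@@]1(CC(C(C)=O)C(OC)OC)O[C@@H](C(C)(C)C)OC1=O | intermediate
7 | (S,E)-4-hydroxy-6-(methoxymethylene)-4-methylcyclohexane-1,3-dione | CO/C=C1\C[C@](C)(O)C(=O)CC1=O | intermediate
8 | bis-silyl ether, not isolated: (S,E)-6-(methoxymethylene)-4-methyl-3,4-bis(triethylsilyloxy)cyclohex-2-en-1-one (drawn as the C4a enol ether; the regiochemistry is irrelevant) | CO/C=C1\C[C@](C)(O[Si](CC)(CC)CC)C(=O)C=C1O[Si](CC)(CC)CC | intermediate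
9 | (S,E)-6-(methoxymethylene)-4-methyl-4-(triethylsilyloxy)cyclohexane-1,3-dione | CO/C=C1\C[C@](C)(O[Si](CC)(CC)CC)C(=O)CC1=O | intermediate
10 | (S,E)-6-(methoxymethylene)-4-methyl-3-oxo-4-(triethylsilyloxy)cyclohex-1-en-1-yl trifluoromethanesulfonate | CO/C=C1\C[C@](C)(O[Si](CC)(CC)CC)C(=O)C=C1OS(=O)(=O)C(F)(F)F | intermediate
11 | tert-butyl bromoacetate | BrCC(=O)OC(C)(C)C | starting material
12 | bromozinc tert-butyl acetate (Reformatsky reagent) | Br[Zn]CC(=O)OC(C)(C)C | intermediate
13 | coupled ester, not isolated: tert-butyl 2-[(S,E)-6-(methoxymethylene)-4-methyl-3-oxo-4-(triethylsilyloxy)cyclohex-1-en-1-yl]acetate | CO/C=C1\C[C@](C)(O[Si](CC)(CC)CC)C(=O)C=C1CC(=O)OC(C)(C)C | intermediate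
14 | hydroxy acid, not isolated: 2-[(S,E)-4-hydroxy-6-(methoxymethylene)-4-methyl-3-oxocyclohex-1-en-1-yl]acetic acid | CO/C=C1\C[C@](C)(O)C(=O)C=C1CC(=O)O | intermediate
15 | (S)-7-hydroxy-7-methyl-7,8-dihydro-4H-isochromene-3,6-dione | O=C1CC2=CC(=O)[C@@](C)(O)CC2=CO1 | intermediate
16 | (S)-7-hydroxy-7-methyl-6-oxo-7,8-dihydro-6H-isochromen-3-yl trifluoromethanesulfonate | FC(F)(F)S(=O)(=O)OC1=CC2=CC(=O)[C@@](C)(O)CC2=CO1 | intermediate
17 | prop-2-yn-1-yl acetate | CC(=O)OCC#C | starting material
18 | (E)-3-(4,4,5,5-tetramethyl-1,3,2-dioxaborolan-2-yl)prop-2-en-1-yl acetate | CC(=O)OC/C=C/B1OC(C)(C)C(C)(C)O1 | intermediate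
19 | (S)-3-[(E)-3-acetoxyprop-1-enyl]-7-hydroxy-7-methyl-7,8-dihydro-6H-isochromen-6-one | CC(=O)OC/C=C/C1=CC2=CC(=O)[C@@](C)(O)CC2=CO1 | intermediate
20 | orsellinic acid | Cc1cc(O)cc(O)c1C(=O)O | starting material
21 | tert-butyldimethylsilyl 2,4-bis(tert-butyldimethylsilyloxy)-6-methylbenzoate | Cc1cc(O[Si](C)(C)C(C)(C)C)cc(O[Si](C)(C)C(C)(C)C)c1C(=O)O[Si](C)(C)C(C)(C)C | intermediate
22 | 2,4-bis(tert-butyldimethylsilyloxy)-6-methylbenzoyl chloride | Cc1cc(O[Si](C)(C)C(C)(C)C)cc(O[Si](C)(C)C(C)(C)C)c1C(Cl)=O | intermediate
23 | (S)-3-[(E)-3-acetoxyprop-1-enyl]-7-methyl-6-oxo-7,8-dihydro-6H-isochromen-7-yl 2,4-bis(tert-butyldimethylsilyloxy)-6-methylbenzoate | CC(=O)OC/C=C/C1=CC2=CC(=O)[C@@](C)(OC(=O)c3c(C)cc(O[Si](C)(C)C(C)(C)C)cc3O[Si](C)(C)C(C)(C)C)CC2=CO1 | intermediate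
24 | (S)-3-[(E)-3-acetoxyprop-1-enyl]-7-methyl-6-oxo-7,8-dihydro-6H-isochromen-7-yl 2,4-dihydroxy-6-methylbenzoate | CC(=O)OC/C=C/C1=CC2=CC(=O)[C@@](C)(OC(=O)c3c(C)cc(O)cc3O)CC2=CO1 | target

## Step count and least certain steps

Total: 14 steps. Longest linear sequence: 9 steps (1, 3, 4, 5, 7, 8, 10, 13, 14). Steps 2, 6, 9, 11 and 12 are side branches.

**Step 7 (key step).** The most likely failure is slow transmetalation of the zinc enolate, which would let uncatalysed conjugate addition–elimination at C1 or hydrolytic loss of the triflate compete. In the acid stage, incomplete desilylation or an acid-promoted α-ketol shift could interfere. The fallback makes the addition–elimination reactivity the productive path and needs no palladium. It sets out from 10: sodium di-tert-butyl malonate (NaH, di-tert-butyl malonate, THF, 0 °C) should displace the triflate at C4a, the β-carbon with the far better leaving group, to give di-tert-butyl 2-[(S,E)-6-(methoxymethylene)-4-methyl-3-oxo-4-(triethylsilyloxy)cyclohex-1-en-1-yl]malonate F1. CF3CO2H in CH2Cl2, then gentle warming, should cleave both esters and the silyl ether, decarboxylate the malonic acid and close the lactone. The fallback returns to the route at 15.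

**Step 13.** Esterification may stall because both partners are hindered, and the acylium-type electrophile may instead attack the nucleophilic C5 position or ionise the allylic acetate. The fallback changes the acyl donor and the mechanism. It sets out from 20 and 19. Acetone with (CF3CO)2O in CF3CO2H should convert 20 into 7-hydroxy-2,2,5-trimethyl-4H-1,3-benzodioxin-4-one F2, which is silylated (t-BuMe2SiCl, imidazole) to 7-(tert-butyldimethylsilyloxy)-2,2,5-trimethyl-4H-1,3-benzodioxin-4-one F3. The sodium alkoxide of 19 (NaN(SiMe3)2, THF, −78 °C) should open F3 at the acyl carbon, where the ortho oxygen is tied back in the ring, with loss of acetone. This gives (S)-3-[(E)-3-acetoxyprop-1-enyl]-7-methyl-6-oxo-7,8-dihydro-6H-isochromen-7-yl 4-(tert-butyldimethylsilyloxy)-2-hydroxy-6-methylbenzoate F4, and HF·pyridine completes the synthesis. The fallback returns to the route at 24.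

**Step 3.** The lithium enolate may add to the carbonyl of 5 instead of its terminus, or the sequence may stop after the conjugate addition because liberated methoxide opens the dioxolanone before the Claisen closure. The fallback separates the two events and changes the acyl acceptor. It sets out from 6, isolated by quenching the first stage at −78 °C with acetic acid. NaOMe (cat.) in MeOH should give methyl (2S)-4-(dimethoxymethyl)-2-hydroxy-2-methyl-5-oxohexanoate F5 with release of pivalaldehyde. Et3SiOTf and 2,6-lutidine should give methyl (2S)-4-(dimethoxymethyl)-2-methyl-5-oxo-2-(triethylsilyloxy)hexanoate F6. KOt-Bu in THF at 0 °C should then effect Claisen closure of the acetyl enolate onto the methyl ester and loss of methanol from the acetal. The fallback returns to the route at 9, so step 4 is not needed.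

**Step 5.** Sulfonylation may occur on the C6 oxygen of the diketonate instead of the C4a oxygen and give the regioisomeric triflate. The fallback uses a different control element. It sets out from 7, in which the free C7 hydroxyl ties up the C6 oxygen by an internal hydrogen bond. PhNTf2 and Et3N in CH2Cl2 should give (S,E)-4-hydroxy-6-(methoxymethylene)-4-methyl-3-oxocyclohex-1-en-1-yl trifluoromethanesulfonate F7, and Et3SiOTf with 2,6-lutidine then silylates the tertiary alcohol. The fallback returns to the route at 10.

**Step 10.** Zerovalent palladium may ionise the allylic acetate of 18 or of the product, or aqueous base may hydrolyse the ketene acetal triflate before transmetalation. The fallback removes the acetate from the coupling. It sets out from 16, which is coupled under the same catalyst with commercial (E)-3-(tert-butyldimethylsilyloxy)prop-1-enylboronic acid pinacol ester to give (S)-3-[(E)-3-(tert-butyldimethylsilyloxy)prop-1-enyl]-7-hydroxy-7-methyl-7,8-dihydro-6H-isochromen-6-one F8. HF·pyridine should give (S)-7-hydroxy-3-[(E)-3-hydroxyprop-1-enyl]-7-methyl-7,8-dihydro-6H-isochromen-6-one F9. Ac2O in pyridine at 0 °C acetylates only the primary hydroxyl. The fallback returns to the route at 19.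

**Step 2.** The Mannich condensation may take place at the methyl group, or the acidic medium may eliminate methanol from the acetal; the product may also polymerise on heating. The fallback separates C–C bond formation from elimination and avoids acid and heat. It sets out from 4: dimethylmethyleneiminium iodide in MeCN at rt should give 3-(dimethoxymethyl)-4-(dimethylamino)butan-2-one F10, MeI gives [2-(dimethoxymethyl)-3-oxobutyl]trimethylammonium iodide F11, and aq NaHCO3/CH2Cl2 at 0 °C eliminates trimethylamine. The fallback returns to the route at 5.

## Further compounds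

F1 | step 7 | di-tert-butyl 2-[(S,E)-6-(methoxymethylene)-4-methyl-3-oxo-4-(triethylsilyloxy)cyclohex-1-en-1-yl]malonate | CO/C=C1\C[C@](C)(O[Si](CC)(CC)CC)C(=O)C=C1C(C(=O)OC(C)(C)C)C(=O)OC(C)(C)C
F2 | step 13 | 7-hydroxy-2,2,5-trimethyl-4H-1,3-benzodioxin-4-one | Cc1cc(O)cc2OC(C)(C)OC(=O)c12
F3 | step 13 | 7-(tert-butyldimethylsilyloxy)-2,2,5-trimethyl-4H-1,3-benzodioxin-4-one | Cc1cc(O[Si](C)(C)C(C)(C)C)cc2OC(C)(C)OC(=O)c12
F4 | step 13 | (S)-3-[(E)-3-acetoxyprop-1-enyl]-7-methyl-6-oxo-7,8-dihydro-6H-isochromen-7-yl 4-(tert-butyldimethylsilyloxy)-2-hydroxy-6-methylbenzoate | CC(=O)OC/C=C/C1=CC2=CC(=O)[C@@](C)(OC(=O)c3c(C)cc(O[Si](C)(C)C(C)(C)C)cc3O)CC2=CO1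
F5 | step 3 | methyl (2S)-4-(dimethoxymethyl)-2-hydroxy-2-methyl-5-oxohexanoate | COC(=O)[C@@](C)(O)CC(C(C)=O)C(OC)OC
F6 | step 3 | methyl (2S)-4-(dimethoxymethyl)-2-methyl-5-oxo-2-(triethylsilyloxy)hexanoate | COC(=O)[C@@](C)(O[Si](CC)(CC)CC)CC(C(C)=O)C(OC)OC
F7 | step 5 | (S,E)-4-hydroxy-6-(methoxymethylene)-4-methyl-3-oxocyclohex-1-en-1-yl trifluoromethanesulfonate | CO/C=C1\C[C@](C)(O)C(=O)C=C1OS(=O)(=O)C(F)(F)F
F8 | step 10 | (S)-3-[(E)-3-(tert-butyldimethylsilyloxy)prop-1-enyl]-7-hydroxy-7-methyl-7,8-dihydro-6H-isochromen-6-one | CC(C)(C)[Si](C)(C)OC/C=C/C1=CC2=CC(=O)[C@@](C)(O)CC2=CO1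
F9 | step 10 | (S)-7-hydroxy-3-[(E)-3-hydroxyprop-1-enyl]-7-methyl-7,8-dihydro-6H-isochromen-6-one | OC/C=C/C1=CC2=CC(=O)[C@@](C)(O)CC2=CO1
F10 | step 2 | 3-(dimethoxymethyl)-4-(dimethylamino)butan-2-one | CC(=O)C(CN(C)C)C(OC)OC
F11 | step 2 | [2-(dimethoxymethyl)-3-oxobutyl]trimethylammonium iodide | CC(=O)C(C[N+](C)(C)C)C(OC)OC.[I-]
A1 | alternative 1 | (S,E)-4-hydroxy-6-(methoxymethylene)-4-methylcyclohexane-1,3-dione | CO/C=C1\C[C@](C)(O)C(=O)CC1=O
A2 | alternative 2 | (E)-3-[4-(2-oxoethylidene)-5-(2-oxopropyl)-4H-pyran-2-yl]prop-2-en-1-yl acetate | CC(=O)OC/C=C/C1=CC(=CC=O)C(CC(C)=O)=CO1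
A3 | alternative 2 | (S)-3-[(E)-3-acetoxyprop-1-enyl]-7-hydroxy-7-methyl-7,8-dihydro-6H-isochromen-6-one | CC(=O)OC/C=C/C1=CC2=CC(=O)[C@@](C)(O)CC2=CO1
A4 | alternative 3 | (S,E)-4-(methoxymethylene)-3,6-dimethyl-6-(triethylsilyloxy)cyclohex-2-en-1-one | CO/C=C1\C[C@](C)(O[Si](CC)(CC)CC)C(=O)C=C1C
A5 | alternative 3 | (E)-4-acetoxybut-2-enoyl chloride | CC(=O)OC/C=C/C(Cl)=O
A6 | alternative 3 | (S)-3-[(E)-3-acetoxyprop-1-enyl]-7-methyl-7-(triethylsilyloxy)-7,8-dihydro-6H-isochromen-6-one | CC(=O)OC/C=C/C1=CC2=CC(=O)[C@@](C)(O[Si](CC)(CC)CC)CC2=CO1
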